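The ratio of the rate of target to the rate of second product holds no time, so a meeting on this flask opened with it.

| setting | spring | dusk | dawn | alpha | zeta |
|---|---|---|---|---|---|
| solid substrate | 0.010 M | 0.010 M | 0.010 M | 0.010 M | 0.010 M |
| reagent | 0.34 equiv | 1.6 equiv | 1.05 equiv | 1.05 equiv | 0.260 equiv |
| second substrate | 1 equiv | 1 equiv | 0.87 equiv | 1.00 equiv | 0.500 equiv |
| remark | run made earlier | run made earlier | run made earlier |  |  |
| time |  |  |  | 40 h | 40 h |

- spring (time / h: target / %): 4.00: 3; 10.0: 1; 20.0: 2; 30.0: 3
- dusk (time / h: target / %): 2.50: 8; 5.00: 15; 12.0: 29; 30.0: 55
- dawn (time / h: target / %): 8.00: 13; 15.0: 17; 20.0: 21; 30.0: 22

(readings scatter by 2 percentage points)

- a species is counted by the solid substrate in it: one idle adduct counts as two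
- amounts and yields of target count idle adduct too
- given per volume of solution although it is solid: solid substrate
- the earlier runs were read with a standard deviation of 2 percentage points
- reactions considered so far: starting material + reagent -> target; second substrate + reagent -> second product; starting material + target <-> idle adduct; solid substrate <-> starting material; starting material + second substrate -> cross product
- at the start none of the solid substrate is in solution
- what has only dissolved of solid substrate counts as not reacted
- in an amount of target, one idle adduct counts as one target

- the flask that ends with the higher amount of target, in percent of the solid substrate charged, or "neither" when 2 percentage points or less lies between them (alpha / zeta / neither)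
- final target, as a percentage of the solid substrate charged, in alpha
- final target, as a percentage of the solid substrate charged, in zeta

The first speaker noted that both steps spend reagent. So amounts give target's share of the spent reagent, which is an average over the run and not the ratio at one moment. In spring, target averaged 2.25% and stayed flat within scatter. She took all 0.34 equiv of reagent as spent, so target had received 6.62% of it.

The second speaker concluded that in spring second substrate took nearly all the reagent, so he proposed counting instead. One reagent makes one target or one second product. One second substrate makes one second product or one cross product. Subtracting gives target = surplus + cross product + second substrate left − reagent left. The surplus is reagent minus second substrate as charged. For alpha it is 0.0500, the surplus balance.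

He tried this on dawn. Its surplus is 0.180, and its last reading exceeds that by 4.00%. Adding this reading to alpha's surplus gave his reckoning of 9.00%.

The third speaker took zeta, whose surplus is −0.240, so reagent is the limiting reagent. Zeta starts with half the second substrate of spring. At equal [starting material], she doubled spring's share, which gave 3.44%. The meeting expected more target in alpha than in zeta.

The forecast named alpha, with 9.5% and 4%, and concluded: “Alpha should end higher”.

The simulation names alpha, with 13.8% in alpha and 2.85% in zeta.

    starting material + reagent → target (k = 0.360 /M/min)
    second substrate + reagent → second product (k = 1.80 /M/min)
    starting material + target ⇌ idle adduct, settled at all times (K = 84.0 /M)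
    solid substrate ⇌ starting material, rate k4*(cs4 - [starting material]) while solid is left; crystals form when [starting material] > cs4 (solubility = 3.70 mM, k = 0.0100 /min)
    starting material + second substrate → cross product (k = 0.170 /M/min)

In alpha, the step from second substrate to second product had 89% of its turnover behind it after 4.00 h, and the step to target had 66% behind it after 8.00 h. Cross product then rose from 6.17% at 20.0 h to 7.74% at 40.0 h, with 1.3% of second substrate and 0.21% of reagent left, so alpha's balance reads 13.8%. The neighbour of alpha with 0.250 equiv of second substrate has a surplus of 0.800, keeps 8.3% of its reagent and ends with 71.7% of target.

The runs are simulated with constants of no real substance, and the scatter is random.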